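**Retrosynthetic overview**
- The C11 hydroperoxide and the C6=C7 double bond come from a singlet-oxygen ene reaction on the 3-O-angeloyl eudesm-7(11)-en-8-one. The angelate is put on late, and the isopropylidene comes from aldol condensation of the C8 ketone with acetone.
- The ring-A triad (3β-O, 4α-OH, 5α-H) comes from a 4-methyl-Δ4-3-ketone by Birch reductive silylation, Rubottom oxidation and hydride reduction, with the C8 ketone masked as a dioxolane.
- Key disconnection: the ring-B cyclohexanone (C8=O β to the quaternary C10) comes from a one-carbon ring expansion of an α-quaternary cyclopentanone by 1,2-shift of the quaternary carbon.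
- The hydrindenedione comes from 2-methylcyclopentane-1,3-dione and ethyl vinyl ketone (asymmetric Hajos–Parrish annulation sets C10).
- Ring order: ring A (six-membered enone) is formed first by annulation; ring B is formed second by expanding the five-membered ring.

Assumption: positions are given in eudesmane numbering (C10 = angular-methyl carbon, C5 = ring-fusion CH, C8 = ring-B carbonyl); the given SMILES corresponds to (3S,4S,5R,10R).

**Step 1**
Reactants: 1 2-methylcyclopentane-1,3-dione; 2 pent-1-en-3-one (ethyl vinyl ketone)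
Product: 4 (7aS)-4,7a-dimethyl-2,3,7,7a-tetrahydro-1H-indene-1,5(6H)-dione, via Michael triketone 3 (not isolated)
Conditions: 2 (1.5 equiv), H2O, AcOH (cat.), 75 °C; evaporate; (S)-phenylalanine (1.0 equiv), (1S)-(+)-10-camphorsulfonic acid (0.5 equiv), DMF, 30→70 °C
Reagents that add atoms: none
Why: Michael addition followed by the Hajos–Parrish (Eder–Sauer–Wiechert) enamine aldol condensation, in which the (S)-phenylalanine-derived enamine of the side-chain ketone attacks one of the two enantiotopic ring carbonyls and so fixes the quaternary centre as 7aS (about 90–95% ee, raised by one recrystallisation).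

**Step 2**
Reactants: 4 (7aS)-4,7a-dimethyl-2,3,7,7a-tetrahydro-1H-indene-1,5(6H)-dione
Product: 7 (4aR)-1,4a-dimethyl-4,4a,7,8-tetrahydronaphthalene-2,6(3H,5H)-dione, via dibromomethyl carbinolate 5 (not isolated), via oxido magnesium carbenoid 6 (not isolated)
Conditions: CHBr3 (1.3 equiv), i-PrMgCl·LiCl (1.3 equiv), THF, −78 °C; then 4 + LaCl3·2LiCl (0.3 equiv), −78 °C, 1 h; then i-PrMgCl·LiCl (1.5 equiv), −78→0 °C; aq. NH4Cl
Reagents that add atoms: bromoform BrC(Br)Br
Why: Proposed new method: a one-flask all-magnesium β-oxido-carbenoid ring enlargement in which LaCl3-activated Br2CHMgCl adds 1,2 to the more electrophilic non-conjugated cyclopentanone (α-face, anti to the angular methyl) rather than to the deactivated α-methyl enone, a second i-PrMgCl·LiCl performs Br/Mg exchange faster than it attacks the enone, and the carbenoid expels bromide with 1,2-shift of the more electron-rich fully substituted carbon with retention (the centre is carried over unchanged, 7aS in 4 = 4aR in 7) to give the six-ring magnesium enolate that is protonated to 7; the closest known reaction type is the lithium β-oxido carbenoid one-carbon ring enlargement of simple cycloalkanones (CH2Br2/amide base, then n-BuLi), which to our knowledge has not been shown on an α-quaternary cyclopentanone inside an unprotected enedione or as an enone-tolerant Turbo-Grignard/lanthanum protocol.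

**Step 3**
Reactants: 7 (4aR)-1,4a-dimethyl-4,4a,7,8-tetrahydronaphthalene-2,6(3H,5H)-dione
Product: 8 (4aR)-6,6-(ethylenedioxy)-1,4a-dimethyl-4,4a,5,6,7,8-hexahydronaphthalen-2(3H)-one
Conditions: ethylene glycol, p-TsOH·H2O (cat.), 4 Å MS, rt
Reagents that add atoms: ethylene glycol OCCO
Why: Chemoselective acid-catalysed acetalisation, because the saturated C8 ketone is far more electrophilic than the conjugated ring-A enone carbonyl (the selectivity used for the mono-ketal of the Wieland–Miescher ketone); no stereocentre is formed.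

**Step 4**
Reactants: 8 (4aR)-6,6-(ethylenedioxy)-1,4a-dimethyl-4,4a,5,6,7,8-hexahydronaphthalen-2(3H)-one
Product: 10 [(4aR,8aR)-6,6-(ethylenedioxy)-1,4a-dimethyl-3,4,4a,5,6,7,8,8a-octahydronaphthalen-2-yl]oxy(trimethyl)silane, via lithium enolate 9 (not isolated)
Conditions: Li (2.3 equiv), t-BuOH (1.0 equiv), NH3/THF, −78 °C; isoprene; evaporate NH3; TMSCl, Et3N, THF, −78→0 °C
Reagents that add atoms: chlorotrimethylsilane C[Si](C)(C)Cl
Why: Dissolving-metal (Birch-type) enone reduction with regiospecific enolate trapping (Stork reductive silylation), in which protonation of the pyramidal β-carbanion at C5 gives the trans-decalin (5α-H anti to the 10β-methyl) and the Δ3-enolate is O-silylated before it can equilibrate.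

**Step 5**
Reactants: 10 [(4aR,8aR)-6,6-(ethylenedioxy)-1,4a-dimethyl-3,4,4a,5,6,7,8,8a-octahydronaphthalen-2-yl]oxy(trimethyl)silane
Product: 13 (1S,4aR,8aR)-6,6-(ethylenedioxy)-1-hydroxy-1,4a-dimethyloctahydronaphthalen-2(1H)-one, via siloxy epoxide 11 (not isolated), via silyloxy ketone 12 (not isolated)
Conditions: mCPBA (1.1 equiv), NaHCO3, CH2Cl2, −20 °C; then K2CO3 (cat.), MeOH, 0 °C
Reagents that add atoms: meta-chloroperoxybenzoic acid OOC(=O)c1cccc(Cl)c1
Why: Rubottom oxidation, in which mCPBA epoxidises the tetrasubstituted silyl enol ether from the α-face because the β-face of C4 is blocked by the syn-axial C10 methyl, and 1,4-silyl migration then methanolysis give the 4α-hydroxy-4β-methyl ketone (4S).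

**Step 6**
Reactants: 13 (1S,4aR,8aR)-6,6-(ethylenedioxy)-1-hydroxy-1,4a-dimethyloctahydronaphthalen-2(1H)-one
Product: 15 (4aR,5S,6S,8aR)-5,6-dihydroxy-5,8a-dimethyloctahydronaphthalen-2(1H)-one, via ketal diol 14 (not isolated)
Conditions: NaBH4, MeOH, 0 °C; then 2 M HCl, THF, rt
Reagents that add atoms: water O
Why: Borohydride reduction by axial (α-face) hydride attack, the equatorial approach being screened by the axial 4β-methyl, gives the equatorial 3β-alcohol (3S, trans-diequatorial to the 4α-OH), and the aqueous acid then hydrolyses the dioxolane to the C8 ketone.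

**Step 7**
Reactants: 15 (4aR,5S,6S,8aR)-5,6-dihydroxy-5,8a-dimethyloctahydronaphthalen-2(1H)-one; 16 acetone
Product: 18 (3R,4aR,5S,6S,8aR)-5,6-dihydroxy-3-(2-hydroxypropan-2-yl)-5,8a-dimethyloctahydronaphthalen-2(1H)-one, via trilithium enolate 17 (not isolated)
Conditions: LDA (3.3 equiv), THF, −78 °C; acetone (5 equiv), −78 °C; AcOH, −78 °C
Reagents that add atoms: none
Why: Directed (kinetic lithium enolate) aldol addition, in which LDA, after deprotonating both hydroxyls, removes the axial C7 proton because C9 is neopentyl next to the quaternary C10, and the Δ7-enolate adds to acetone; the new C7 centre (drawn as the equatorial epimer) is lost in step 8, so both epimers are used.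

**Step 8**
Reactants: 18 (3R,4aR,5S,6S,8aR)-5,6-dihydroxy-3-(2-hydroxypropan-2-yl)-5,8a-dimethyloctahydronaphthalen-2(1H)-one
Product: 19 (4aR,5S,6S,8aR)-5,6-dihydroxy-5,8a-dimethyl-3-(propan-2-ylidene)octahydronaphthalen-2(1H)-one
Conditions: p-TsOH·H2O (0.1 equiv), benzene, 60 °C, 1 h
Reagents that add atoms: none
Why: Acid-catalysed dehydration of the tertiary β-ketol through the enol (completing the aldol condensation) gives the conjugated tetrasubstituted isopropylidene ketone as the thermodynamic pulegone-type enone, under conditions where the isolated 3,4-diol does not ionise; no stereocentre is formed.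

**Step 9**
Reactants: 19 (4aR,5S,6S,8aR)-5,6-dihydroxy-5,8a-dimethyl-3-(propan-2-ylidene)octahydronaphthalen-2(1H)-one; 20 angelic acid [(2Z)-2-methylbut-2-enoic acid]
Product: 22 (1S,2S,4aR,8aR)-1-hydroxy-1,4a-dimethyl-6-oxo-7-(propan-2-ylidene)decahydronaphthalen-2-yl (2Z)-2-methylbut-2-enoate, via angelic mixed anhydride 21 (not isolated)
Conditions: 20 (3 equiv), 2,4,6-trichlorobenzoyl chloride (3 equiv), Et3N (3 equiv), toluene, rt, 2 h; then 19, toluene, 80 °C
Reagents that add atoms: none
Why: Yamaguchi esterification through the mixed anhydride without a nucleophilic catalyst acylates the equatorial secondary 3β-OH while the tertiary 4α-OH is inert, and avoids the Z→E (angelate→tiglate) isomerisation seen with carbodiimide/DMAP; no stereocentre is touched.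

**Step 10**
Reactants: 22 (1S,2S,4aR,8aR)-1-hydroxy-1,4a-dimethyl-6-oxo-7-(propan-2-ylidene)decahydronaphthalen-2-yl (2Z)-2-methylbut-2-enoate
Product: 23 (1S,2S,4aR,8aR)-7-(2-hydroperoxypropan-2-yl)-1-hydroxy-1,4a-dimethyl-6-oxo-1,2,3,4,4a,5,6,8a-octahydronaphthalen-2-yl (2Z)-2-methylbut-2-enoate
Conditions: O2, tetraphenylporphyrin (cat.), hν (white LED), CH2Cl2, −20 °C
Reagents that add atoms: dioxygen O=O
Why: Schenck ene reaction of singlet oxygen with the s-cis enone, whose geminal (carbonyl-directed) selectivity abstracts the allylic C6–H on the branch attached to the α-carbon and places the O–O bond at C11, gives the 11-hydroperoxy-Δ6-8-one directly, while the electron-poor trisubstituted angelate reacts far more slowly; no stereocentre is created.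

**Compound list**
1 | 2-methylcyclopentane-1,3-dione | CC1C(=O)CCC1=O | starting material
2 | pent-1-en-3-one (ethyl vinyl ketone) | CCC(=O)C=C | starting material
3 | 2-methyl-2-(3-oxopentyl)cyclopentane-1,3-dione | CCC(=O)CCC1(C)C(=O)CCC1=O | intermediate
4 | (7aS)-4,7a-dimethyl-2,3,7,7a-tetrahydro-1H-indene-1,5(6H)-dione | C[C@]12CCC(=O)C(C)=C1CCC2=O | intermediate
5 | chloromagnesium (1S,7aS)-1-(dibromomethyl)-4,7a-dimethyl-5-oxo-2,3,5,6,7,7a-hexahydro-1H-inden-1-olate (CHBr2 α, O β) | C[C@]12CCC(=O)C(C)=C1CC[C@@]2(O[Mg]Cl)C(Br)Br | intermediate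
6 | chloromagnesium (7aS)-1-[bromo(chloromagnesio)methyl]-4,7a-dimethyl-5-oxo-2,3,5,6,7,7a-hexahydro-1H-inden-1-olate (β-oxido carbenoid, carbenoid carbon not configurationally defined) | C[C@]12CCC(=O)C(C)=C1CC[C@@]2(O[Mg]Cl)C(Br)[Mg]Cl | intermediate
7 | (4aR)-1,4a-dimethyl-4,4a,7,8-tetrahydronaphthalene-2,6(3H,5H)-dione (11,12,13-trinoreudesm-4-ene-3,8-dione) | C[C@]12CCC(=O)C(C)=C1CCC(=O)C2 | intermediate
8 | (4aR)-6,6-(ethylenedioxy)-1,4a-dimethyl-4,4a,5,6,7,8-hexahydronaphthalen-2(3H)-one (C8 dioxolane of 7) | C[C@]12CCC(=O)C(C)=C1CCC3(OCCO3)C2 | intermediate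
9 | lithium (4aR,8aR)-6,6-(ethylenedioxy)-1,4a-dimethyl-3,4,4a,5,6,7,8,8a-octahydronaphthalen-2-olate (Δ3-enolate, 5α-H) | C[C@]12CCC(O[Li])=C(C)[C@@H]1CCC3(OCCO3)C2 | intermediate
10 | [(4aR,8aR)-6,6-(ethylenedioxy)-1,4a-dimethyl-3,4,4a,5,6,7,8,8a-octahydronaphthalen-2-yl]oxy(trimethyl)silane (trans-fused Δ3 silyl enol ether) | C[C@]12CCC(O[Si](C)(C)C)=C(C)[C@@H]1CCC3(OCCO3)C2 | intermediate
11 | 3α,4α-epoxy-3β-(trimethylsilyloxy) derivative of 10 (epoxide on the α-face, 4β-methyl) | C[C@]12CC[C@@]3(O[Si](C)(C)C)O[C@@]3(C)[C@@H]1CCC4(OCCO4)C2 | intermediate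
12 | (1S,4aR,8aR)-6,6-(ethylenedioxy)-1,4a-dimethyl-1-(trimethylsilyloxy)octahydronaphthalen-2(1H)-one | C[C@]12CCC(=O)[C@@](C)(O[Si](C)(C)C)[C@@H]1CCC3(OCCO3)C2 | intermediate
13 | (1S,4aR,8aR)-6,6-(ethylenedioxy)-1-hydroxy-1,4a-dimethyloctahydronaphthalen-2(1H)-one (4α-OH, 4β-Me, 5α-H) | C[C@]12CCC(=O)[C@@](C)(O)[C@@H]1CCC3(OCCO3)C2 | intermediate
14 | (1S,2S,4aR,8aR)-6,6-(ethylenedioxy)-1,4a-dimethyldecahydronaphthalene-1,2-diol (3β,4α-diol, C8 dioxolane) | C[C@]12CC[C@H](O)[C@@](C)(O)[C@@H]1CCC3(OCCO3)C2 | intermediate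
15 | (4aR,5S,6S,8aR)-5,6-dihydroxy-5,8a-dimethyloctahydronaphthalen-2(1H)-one (3β,4α-dihydroxy-11,12,13-trinoreudesman-8-one) | C[C@]12CC[C@H](O)[C@@](C)(O)[C@@H]1CCC(=O)C2 | intermediate
16 | acetone | CC(C)=O | starting material
17 | trilithium salt of 15 (3,4-dialkoxide and Δ7-enolate) | C[C@]12CC[C@H](O[Li])[C@@](C)(O[Li])[C@@H]1CC=C(O[Li])C2 | intermediate
18 | (3R,4aR,5S,6S,8aR)-5,6-dihydroxy-3-(2-hydroxypropan-2-yl)-5,8a-dimethyloctahydronaphthalen-2(1H)-one (3β,4α,11-trihydroxyeudesman-8-one, equatorial C7 epimer drawn) | C[C@]12CC[C@H](O)[C@@](C)(O)[C@@H]1C[C@H](C(C)(C)O)C(=O)C2 | intermediate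
19 | (4aR,5S,6S,8aR)-5,6-dihydroxy-5,8a-dimethyl-3-(propan-2-ylidene)octahydronaphthalen-2(1H)-one (3β,4α-dihydroxyeudesm-7(11)-en-8-one) | C[C@]12CC[C@H](O)[C@@](C)(O)[C@@H]1CC(=C(C)C)C(=O)C2 | intermediate
20 | angelic acid, (2Z)-2-methylbut-2-enoic acid | C/C=C(/C)C(=O)O | starting material
21 | (2Z)-2-methylbut-2-enoic 2,4,6-trichlorobenzoic anhydride | C/C=C(/C)C(=O)OC(=O)c1c(Cl)cc(Cl)cc1Cl | intermediate
22 | (1S,2S,4aR,8aR)-1-hydroxy-1,4a-dimethyl-6-oxo-7-(propan-2-ylidene)decahydronaphthalen-2-yl (2Z)-2-methylbut-2-enoate (3β-angeloyloxy-4α-hydroxyeudesm-7(11)-en-8-one) | C[C@]12CC[C@H](OC(=O)/C(C)=C\C)[C@@](C)(O)[C@@H]1CC(=C(C)C)C(=O)C2 | intermediate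
23 | (1S,2S,4aR,8aR)-7-(2-hydroperoxypropan-2-yl)-1-hydroxy-1,4a-dimethyl-6-oxo-1,2,3,4,4a,5,6,8a-octahydronaphthalen-2-yl (2Z)-2-methylbut-2-enoate (3β-angeloyloxy-4α-hydroxy-11-hydroperoxyeudesm-6-en-8-one, CNP0161122.1) | C[C@]12CC[C@H](OC(=O)/C(C)=C\C)[C@@](C)(O)[C@@H]1C=C(C(C)(C)OO)C(=O)C2 | target

**Step count and risks**
Total step count: 10. Longest linear sequence: 10 steps (fully linear, 1 → 23).

Three steps most likely to fail:

1. **Step 2 (proposed new ring expansion).** Risks are attack of the carbenoid or the Grignard reagent on the free enone, enolisation of the cyclopentanone, and migration of the CH2 instead of the quaternary carbon. The fallback uses known chemistry, sets out from 4 and returns at 7. Ethane-1,2-dithiol with p-TsOH in AcOH at rt thioketalises the conjugated carbonyl chemoselectively (the neopentyl cyclopentanone is too hindered) to give the spiro-dithiolane of the enone carbonyl F1. The established stoichiometric lithium β-oxido carbenoid ring enlargement (CH2Br2/LiTMP, THF, −95 °C, then n-BuLi 2.1 equiv, −95→−78 °C), known to shift the more substituted α-carbon, gives the ring-expanded dithiolane F2. MeI/CaCO3 in aqueous MeCN unmasks the enone to give 7.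

2. **Step 7 (aldol of the unprotected diol as a trianion).** Risks are poor solubility of the polyanion, proton transfer to acetone and retro-aldol. The fallback sets out from 15 and returns at 18. TMSOTf/Et3N (3.5 equiv, CH2Cl2, 0 °C) silylates both hydroxyls and forms the thermodynamic Δ7 silyl enol ether in one operation, giving the tris(trimethylsilyl) compound F3. Mukaiyama aldol addition to acetone (TiCl4, CH2Cl2, −78 °C) followed by 1 M HCl/MeOH work-up, which cleaves the silyl ethers, delivers 18 without strong base.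

3. **Step 10 (photooxygenation).** Risks are slow competing ene reaction at the angelate on prolonged irradiation and loss of the sensitive hydroperoxide on purification. The fallback sets out from 19 and returns at 23. Photooxygenation before the angelate is present (O2, TPP, hν, CH2Cl2, −20 °C) gives the hydroperoxy diol F4. Selective silylation of the more acidic OOH (TESCl, imidazole, DMF, −40 °C) gives the triethylsilyl peroxide F5. Yamaguchi angeloylation of the 3β-OH as in step 9 (toluene, 60 °C) gives the silyl-protected peroxy angelate F6. HF·pyridine (THF, 0 °C) frees the hydroperoxide 23.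

**Further compounds**
F1 | step 2 | (7aS)-5,5-(ethylenedithio)-4,7a-dimethyl-2,3,5,6,7,7a-hexahydro-1H-inden-1-one (spiro-dithiolane of the enone carbonyl of 4) | C[C@]12CCC3(SCCS3)C(C)=C1CCC2=O
F2 | step 2 | (4aR)-2,2-(ethylenedithio)-1,4a-dimethyl-2,3,4,4a,7,8-hexahydronaphthalen-6(5H)-one (spiro-dithiolane of the enone carbonyl of 7) | C[C@]12CCC3(SCCS3)C(C)=C1CCC(=O)C2
F3 | step 7 | 3β,4α,8-tris(trimethylsilyloxy)-11,12,13-trinoreudesm-7-ene (bis-silyl ether and Δ7 silyl enol ether of 15) | C[C@]12CC[C@H](O[Si](C)(C)C)[C@@](C)(O[Si](C)(C)C)[C@@H]1CC=C(O[Si](C)(C)C)C2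
F4 | step 10 | 3β,4α-dihydroxy-11-hydroperoxyeudesm-6-en-8-one | C[C@]12CC[C@H](O)[C@@](C)(O)[C@@H]1C=C(C(C)(C)OO)C(=O)C2
F5 | step 10 | 3β,4α-dihydroxy-11-(triethylsilylperoxy)eudesm-6-en-8-one | C[C@]12CC[C@H](O)[C@@](C)(O)[C@@H]1C=C(C(C)(C)OO[Si](CC)(CC)CC)C(=O)C2
F6 | step 10 | 3β-angeloyloxy-4α-hydroxy-11-(triethylsilylperoxy)eudesm-6-en-8-one | C[C@]12CC[C@H](OC(=O)/C(C)=C\C)[C@@](C)(O)[C@@H]1C=C(C(C)(C)OO[Si](CC)(CC)CC)C(=O)C2
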